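**Retrosynthetic overview**
- Target 18 ⇐ bicyclic type A enol 17 (C3 prenyl, C5 geranyl, endo C7 prenyl) by a radical cycloisomerization that forms the homoadamantane ring (C3–CH bond), then the cyclopentane (CMe2–CH bond).
- 17 ⇐ hydroxy-adamantane 11: retro-aldol opening, alkenyl addition and allylic deoxygenation give the endo C7 prenyl.
- 11 ⇐ 10 by decarbonylation of the spare enal arm; 10 ⇐ symmetric bis-enal acylphloroglucinol 6 + geranyl bromide by catalytic enantioselective C-geranylation (sets C5), then Michael (C1–C8) and aldol closure in the same flask.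
- 6 ⇐ 2,4,6-trihydroxybenzophenone + 2 × bromo-enal 4 (three steps from diethyl isopropylidenemalonate).
- Ring order: arene (bought) → bicyclo[3.3.1]nonane → adamantane (temporary) → reopened bicycle → homoadamantane → cyclopentane.

Core numbering used in the names: C1 benzoyl bridgehead, C2–C3–C4 the 1,3-dione unit, C5 geranyl bridgehead, C6 CH2, C7 CH, C8 CMe2, C9 bridging ketone.
Assumption: the cinchonidine-derived ammonium salt is taken to give the C5 configuration drawn; if the sense is opposite, the cinchonine-derived pseudoenantiomer is used.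
Assumption: the carbinol carbon in 10, 11, 14 and 15 forms as an unassigned epimer mixture (left undefined in the SMILES) and is erased later; enols are drawn as one tautomer.

**Step 1**
Reactants: 1 diethyl 2-(propan-2-ylidene)propanedioate
Product: 2 2-(propan-2-ylidene)propane-1,3-diol
Conditions: i-Bu2AlH (4.5 equiv), CH2Cl2, −78 → 0 °C; aq. potassium sodium tartrate
Reagents that add atoms: none
Why: 1,2-reduction of both conjugated esters to allylic alcohols by the aluminium hydride leaves the tetrasubstituted olefin untouched; no stereocentre is formed.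

**Step 2**
Reactants: 2 2-(propan-2-ylidene)propane-1,3-diol
Product: 3 2-(hydroxymethyl)-3-methylbut-2-enal
Conditions: MnO2 (10 equiv), CH2Cl2, rt
Reagents that add atoms: none
Why: allylic alcohol oxidation with MnO2 stops after one hydroxyl because the second CH2OH then sits on an electron-poor enal; no stereocentre.

**Step 3**
Reactants: 3 2-(hydroxymethyl)-3-methylbut-2-enal
Product: 4 2-(bromomethyl)-3-methylbut-2-enal
Conditions: PBr3 (0.4 equiv), Et2O, −20 → 0 °C; used crude
Reagents that add atoms: phosphorus tribromide, BrP(Br)Br
Why: SN2 conversion of the primary allylic alcohol to the bromide through its bromophosphite, which the hindered conjugated aldehyde tolerates; no stereocentre.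

**Step 4**
Reactants: 5 2,4,6-trihydroxybenzophenone; 4 2-(bromomethyl)-3-methylbut-2-enal (2.1 equiv)
Product: 6 [3,5-bis(2-formyl-3-methylbut-2-en-1-yl)-2,4,6-trihydroxyphenyl](phenyl)methanone
Conditions: KOH (3.2 equiv), H2O/THF, 0 °C; cold 1 M HCl quench
Reagents that add atoms: none
Why: twofold C-allylation of the phloroglucinol polyanion at its two free ring carbons (the reaction type used for C-prenylation of acylphloroglucinols, protic medium favouring C over O attack) gives an achiral product whose two arm-bearing carbons are homotopic, the cold acidic quench limiting reversible oxa-Michael closure of a phenol onto the enal.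

**Step 5**
Reactants: 6 bis-enal benzophenone; 7 geranyl bromide (1.1 equiv)
Product: 10 type A hydroxy-adamantane carrying C5 geranyl plus the C3 enal arm, via C5-geranylated enal trione 8 (not isolated), via bicyclic endo aldehyde 9 (not isolated)
Conditions: N-(9-anthracenylmethyl)-O-allylcinchonidinium bromide (10 mol %), CsOH·H2O (5 equiv), PhMe/CH2Cl2, 4 Å MS, −40 → 0 °C
Reagents that add atoms: none
Why: Proposed new method: the polyanion of 6 is held as a contact ion pair by the chiral ammonium ion, whose anthracenylmethyl wall covers one face and leaves, on the open face, only one of the two arm-bearing ring carbons open to SN2 attack on 7, so C-geranylation (alkylative dearomatization) sets C5 as the first stereocentre; enolate 8 then closes by Michael addition of the benzoyl-bearing carbon to the β,β-dimethyl enal on C5 (C1–C8 bond) and, after the C7 epimers equilibrate through the enolate, by aldol addition of C3 to endo aldehyde 9, which drains the reversible Michael equilibria (including closure from C3) into the cage, so C1, C3 and C7 follow from C5 by cage geometry; the closest known reactions are the cinchona-ammonium-catalysed enantioselective alkylative dearomatization–annulation of 3,5-diprenyl acylphloroglucinols with an α-(acetoxymethyl) enal (there the enal is the electrophile, here it is already on the ring) and phase-transfer allylation of β-dicarbonyl enolates.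

**Step 6**
Reactants: 10 hydroxy-adamantane with the C3 enal arm
Product: 11 type A hydroxy-adamantane carrying C5 geranyl plus C3 prenyl
Conditions: RhCl(PPh3)3 (1.1 equiv), PhMe, 110 °C
Reagents that add atoms: none
Why: Tsuji–Wilkinson decarbonylation, in which monovalent rhodium inserts into the formyl C–H of the only free aldehyde (the C7 aldehyde is locked as the adamantanol), extrudes CO and reductively eliminates the vinyl C–H, turns the spare enal arm into the C3 prenyl group without touching a stereocentre.

**Step 7**
Reactants: 11 hydroxy-adamantane; 12 2-methylprop-1-enylmagnesium bromide (4 equiv)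
Product: 15 bis(methyl carbonate) of the ring-opened C7 allylic alcohol, via ring-opened endo aldehyde 13 (not isolated), via allylic alcohol 14 (not isolated)
Conditions: 12, CeCl3 (4 equiv), THF, −78 °C, then 11, −78 → −40 °C; then ClCO2Me (6 equiv), −78 → 0 °C
Reagents that add atoms: methyl chloroformate, COC(=O)Cl
Why: deprotonation of the adamantanol triggers retro-aldol cleavage of the C3–CH(OH) bond to the 1,3-diketonate and endo C7 aldehyde 13, which the non-basic alkenylcerium reagent adds to faster than C7 can epimerise (organocerium 1,2-addition, known for such hydroxy-adamantanes), and both oxygens are then capped as carbonates; C7 keeps its configuration and the new carbinol centre is a mixture removed in step 8.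

**Step 8**
Reactants: 15 bis(methyl carbonate)
Product: 17 7-endo type A enol (C3 prenyl, C5 geranyl, C7 prenyl), via enol carbonate 16 (not isolated)
Conditions: Pd(PPh3)4 (10 mol %), Bu3SnH (1.5 equiv, slow addition), THF, rt; then K2CO3 (cat.), MeOH, rt
Reagents that add atoms: none
Why: Tsuji–Trost-type hydrogenolysis, in which zerovalent palladium ionises the allylic carbonate and the tin hydride hands its hydrogen through a palladium hydride to the less substituted, cage-side terminus of the π-allyl, so the olefin stays trisubstituted (prenyl), whereas a formate source would deliver to the CMe2 end; the enol carbonate keeps the diketone from attacking the π-allyl and is then removed by methanolysis, and no stereocentre is touched.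

**Step 9**
Reactants: 17 7-endo type A enol
Product: 18 target CNP0155129.3
Conditions: 4CzIPN (2 mol %), 2,4,6-triisopropylbenzenethiol (5 mol %), 2,6-lutidine (20 mol %), MeCN (5 mM), 450 nm LED, rt
Reagents that add atoms: none
Why: Proposed new method: the excited organic photocatalyst oxidises the 1,3-diketonate of 17 to the C3 radical, which adds to the endo C7 prenyl olefin held over it (seven-membered ring closure, CMe2 end turned to the C4/C6 side away from the C8 methyls, fixing the ring-fusion CH), the tertiary radical then closes 5-exo-trig onto the C3 prenyl olefin through a chair-like transition state that puts the forming isopropyl trans to the CH2 bridge, and the thiol gives the last tertiary radical its hydrogen atom while the thiyl radical is reduced back by the photocatalyst radical anion, so the whole is an isomerization (the bridgehead geranyl group is equatorial on the dione ring and cannot reach C3); the closest known reactions are Mn(OAc)3-mediated oxidative radical cyclization cascades of dearomatized acylphloroglucinols (which end by oxidation, not hydrogen transfer) and photoredox/thiol hydroalkylations of olefins by 1,3-dicarbonyls.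

**Compound list**
1 | diethyl 2-(propan-2-ylidene)propanedioate | CCOC(=O)C(=C(C)C)C(=O)OCC | starting material
2 | 2-(propan-2-ylidene)propane-1,3-diol | CC(C)=C(CO)CO | intermediate
3 | 2-(hydroxymethyl)-3-methylbut-2-enal | CC(C)=C(CO)C=O | intermediate
4 | 2-(bromomethyl)-3-methylbut-2-enal | CC(C)=C(CBr)C=O | intermediate
5 | 2,4,6-trihydroxybenzophenone | O=C(c1ccccc1)c1c(O)cc(O)cc1O | starting material
6 | [3,5-bis(2-formyl-3-methylbut-2-en-1-yl)-2,4,6-trihydroxyphenyl](phenyl)methanone | O=C(c1ccccc1)c1c(O)c(CC(C=O)=C(C)C)c(O)c(CC(C=O)=C(C)C)c1O | intermediate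
7 | geranyl bromide, (2E)-1-bromo-3,7-dimethylocta-2,6-diene | CC(C)=CCC/C(C)=C/CBr | starting material
8 | 2-benzoyl-6-geranyl-4,6-bis(2-formyl-3-methylbut-2-enyl)-3,5-dihydroxycyclohexa-2,4-dien-1-one, quaternary carbon (future C5) as encoded (not isolated) | CC(C)=CCC/C(C)=C/C[C@]1(CC(C=O)=C(C)C)C(=O)C(C(=O)c2ccccc2)=C(O)C(CC(C=O)=C(C)C)=C1O | intermediate
9 | 1-benzoyl-5-geranyl-3-(2-formyl-3-methylbut-2-enyl)-4-hydroxy-8,8-dimethyl-2,9-dioxobicyclo[3.3.1]non-3-ene-7-carbaldehyde, CHO endo (over the C2–C4 bridge) (not isolated) | CC(C)=CCC/C(C)=C/C[C@@]12C[C@@H](C=O)C(C)(C)[C@](C(=O)c3ccccc3)(C2=O)C(=O)C(CC(C=O)=C(C)C)=C1O | intermediate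
10 | hydroxy-adamantane-2,4,9-trione: C1 benzoyl, C5 geranyl, C8 gem-dimethyl, C3 2-formyl-3-methylbut-2-enyl, CH(OH) bridge between C3 and C7 | CC(C)=CCC/C(C)=C/C[C@@]12C[C@H]3C(O)[C@@](CC(C=O)=C(C)C)(C1=O)C(=O)[C@@](C(=O)c1ccccc1)(C2=O)C3(C)C | intermediate
11 | hydroxy-adamantane-2,4,9-trione: C1 benzoyl, C5 geranyl, C8 gem-dimethyl, C3 prenyl, CH(OH) bridge between C3 and C7 | CC(C)=CCC/C(C)=C/C[C@@]12C[C@H]3C(O)[C@@](CC=C(C)C)(C1=O)C(=O)[C@@](C(=O)c1ccccc1)(C2=O)C3(C)C | intermediate
12 | 2-methylprop-1-enylmagnesium bromide | CC(C)=C[Mg]Br | starting material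
13 | 1-benzoyl-5-geranyl-4-hydroxy-8,8-dimethyl-2,9-dioxo-3-prenylbicyclo[3.3.1]non-3-ene-7-carbaldehyde, CHO endo (not isolated) | CC(C)=CCC/C(C)=C/C[C@@]12C[C@@H](C=O)C(C)(C)[C@](C(=O)c3ccccc3)(C2=O)C(=O)C(CC=C(C)C)=C1O | intermediate
14 | as 13 but with endo C7 1-hydroxy-3-methylbut-2-enyl in place of CHO (not isolated) | CC(C)=CCC/C(C)=C/C[C@@]12C[C@@H](C(O)C=C(C)C)C(C)(C)[C@](C(=O)c3ccccc3)(C2=O)C(=O)C(CC=C(C)C)=C1O | intermediate
15 | bis(methyl carbonate) of 14: allylic O-carbonate on the C7 side chain and enol O-carbonate (C4–O drawn, the C2–O isomer behaves alike) | CC(C)=CCC/C(C)=C/C[C@@]12C[C@@H](C(OC(=O)OC)C=C(C)C)C(C)(C)[C@](C(=O)c3ccccc3)(C2=O)C(=O)C(CC=C(C)C)=C1OC(=O)OC | intermediate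
16 | enol methyl carbonate of 17 (not isolated) | CC(C)=CCC/C(C)=C/C[C@@]12C[C@@H](CC=C(C)C)C(C)(C)[C@](C(=O)c3ccccc3)(C2=O)C(=O)C(CC=C(C)C)=C1OC(=O)OC | intermediate
17 | 1-benzoyl-5-geranyl-4-hydroxy-8,8-dimethyl-3,7-diprenylbicyclo[3.3.1]non-3-ene-2,9-dione, C7 prenyl endo | CC(C)=CCC/C(C)=C/C[C@@]12C[C@@H](CC=C(C)C)C(C)(C)[C@](C(=O)c3ccccc3)(C2=O)C(=O)C(CC=C(C)C)=C1O | intermediate
18 | CNP0155129.3: homoadamantane-type trione with fused isopropyl-dimethylcyclopentane, C1 benzoyl, C5 geranyl | CC(C)=CCC/C(C)=C/C[C@@]12C[C@H]3C[C@H]4C(C)(C)[C@H](C(C)C)C[C@]4(C1=O)C(=O)[C@@](C(=O)c1ccccc1)(C2=O)C3(C)C | target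

**Totals**
Total step count: 9.
Longest linear sequence: 9 steps (1 → 2 → 3 → 4 → 6 → 10 → 11 → 15 → 17 → 18).

**Steps most likely to fail, with fallbacks**

Step 5 (new). Risks are O-geranylation, a second geranylation at C3 before the cage closes, Michael closure from C3 instead of C1 (type B skeleton) if the aldol does not drain the equilibrium, and insufficient enantiocontrol with a simple allylic bromide. The fallback sets out from 6 and comes back at 10. The same geranylation–annulation is run without chiral control (LiHMDS, THF, −78 → 0 °C), which relies only on known base-mediated alkylative dearomatization and Michael–aldol closure, to give racemic hydroxy-adamantane F1. F1 is resolved by preparative SFC on an amylose tris(3,5-dimethylphenylcarbamate) phase to give 10.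

Step 6. The enal is tetrasubstituted and hindered, 10 can sit as a lactol between the carbinol and the arm aldehyde, and heating risks retro-aldol followed by loss of the C7 carbon. The fallback sets out from 5 and comes back at 11, with no decarbonylation. Mono-C-prenylation of 5 (prenyl bromide, aq. KOH, 0 °C) gives 3-prenyl-2,4,6-trihydroxybenzophenone F2. One equivalent of 4 under the step 4 conditions gives prenyl/enal benzophenone F3. The step 5 conditions with 7 then take F3 through C5-geranylated prenyl trione F4 and aldehyde 13 directly to 11. The price is site selectivity: geranylation at the prenyl-bearing carbon gives regioisomeric trione F5, which cannot give 11 and is removed by chromatography.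

Step 9 (new). Risks are hydrogen transfer to the first tertiary radical before the 5-exo closure, E/Z scrambling of the geranyl olefin by thiyl radical, and diastereocontrol at the isopropyl-bearing carbon. The fallback sets out from 17 and comes back at 18 by known halogen-atom chemistry. Bromination of the enol (NBS, 1.0 equiv, CH2Cl2, −78 °C) gives C3-bromo trione F6. Slow addition of Bu3SnH with AIBN (PhH, 80 °C) generates the same C3 radical, runs the same two ring closures and ends by hydrogen transfer from tin; early reduction only returns 17, which is recycled.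

**Further compounds**
F1 | step 5 | racemic hydroxy-adamantane (racemate of 10, relative configuration fixed by the cage) | CC(C)=CCC/C(C)=C/CC12CC3C(O)C(CC(C=O)=C(C)C)(C1=O)C(=O)C(C(=O)c1ccccc1)(C2=O)C3(C)C
F2 | step 6 | 3-prenyl-2,4,6-trihydroxybenzophenone | CC(C)=CCc1c(O)cc(O)c(C(=O)c2ccccc2)c1O
F3 | step 6 | [3-(2-formyl-3-methylbut-2-en-1-yl)-2,4,6-trihydroxy-5-(3-methylbut-2-en-1-yl)phenyl](phenyl)methanone | O=C(c1ccccc1)c1c(O)c(CC=C(C)C)c(O)c(CC(C=O)=C(C)C)c1O
F4 | step 6 | C5-geranylated prenyl trione (not isolated) | CC(C)=CCC/C(C)=C/C[C@]1(CC(C=O)=C(C)C)C(=O)C(C(=O)c2ccccc2)=C(O)C(CC=C(C)C)=C1O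
F5 | step 6 | regioisomeric trione geranylated at the prenyl-bearing carbon (by-product, configuration undefined) | CC(C)=CCC/C(C)=C/CC1(CC=C(C)C)C(=O)C(C(=O)c2ccccc2)=C(O)C(CC(C=O)=C(C)C)=C1O
F6 | step 9 | C3-bromo trione (3-bromo-3-prenyl derivative of 17, C3 configuration undefined) | CC(C)=CCC/C(C)=C/C[C@@]12C[C@@H](CC=C(C)C)C(C)(C)[C@](C(=O)c3ccccc3)(C2=O)C(=O)C(Br)(CC=C(C)C)C1=O
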